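## Retrosynthetic overview
1. Last operation: one fluoride desilylation (two aryl silyl ethers and one silyl enol ether) unveils the 2,6-dihydroxyaryl ketone.
2. C5–C6: stereoretentive nickel-catalysed coupling of a (Z)-enol carbamate (C6–C18) with a C1–C5 Grignard reagent whose ketone is hidden as a silyl enol ether.
3. Key bond C8–C9: asymmetric homoaldol addition of a metallated allyl carbamate to the carbonyl carbon of (2E,4Z,7Z)-decatrienal. The carbamate is a homoenolate (d3 synthon for C6–C8), and C8 is the normally electrophilic beta-carbon of a masked C6 aldehyde. This step sets 9R and 6Z together.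
4. The trienal comes from leaf alcohol by Z-selective Wittig reaction with fumaraldehyde mono(dimethyl acetal). The C1–C5 piece comes from 2',6'-dihydroxy-4'-methoxyacetophenone by polyanion alkylation.
5. No ring is formed; the only ring (the arene) is bought.

Assumption: CIP analysis of the given SMILES gives 9R, with the chain numbered from the ketone carbon C1. TBS = tert-butyldimethylsilyl.

## Route

Step 1
Reactants: 1 (Z)-hex-3-en-1-ol
Product: 2 (Z)-1-iodohex-3-ene
Conditions: I2, PPh3, imidazole, CH2Cl2, 0 °C to rt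
Reagents that add atoms: iodine, II
Why: Appel-type iodination displaces the alkoxyphosphonium ion by SN2 under neutral conditions that leave the Z-alkene untouched.

Step 2
Reactants: 2 (Z)-1-iodohex-3-ene
Product: 3 [(Z)-hex-3-en-1-yl]triphenylphosphonium iodide
Conditions: PPh3, MeCN, reflux, 24 h
Reagents that add atoms: triphenylphosphine, c1ccc(cc1)P(c1ccccc1)c1ccccc1
Why: SN2 quaternisation of PPh3 by the unhindered primary iodide gives the crystalline Wittig salt.

Step 3
Reactants: 3 [(Z)-hex-3-en-1-yl]triphenylphosphonium iodide; 4 (E)-4,4-dimethoxybut-2-enal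
Product: 7 (2E,4Z,7Z)-deca-2,4,7-trienal, via ylide 5 (not isolated), via trienal dimethyl acetal 6 (not isolated)
Conditions: NaN(SiMe3)2, THF, −78 °C; 4, −78 to 0 °C; then 5% aq. oxalic acid, 0 °C, 1 h
Reagents that add atoms: water, O
Why: The salt-free Wittig olefination of a non-stabilised ylide is kinetically Z-selective for the new C4=C5 bond, the 2E and 7Z alkenes are carried in unchanged, and the allylic acetal is then hydrolysed by cold dilute acid too weak to isomerise the 2E,4Z-dienal.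

Step 4
Reactants: 8 prop-2-en-1-ol (allyl alcohol)
Product: 9 allyl N,N-diisopropylcarbamate
Conditions: iPr2NC(O)Cl, pyridine, 90 °C, 12 h
Reagents that add atoms: N,N-diisopropylcarbamoyl chloride, CC(C)N(C(C)C)C(=O)Cl
Why: O-Carbamoylation (nucleophilic acyl substitution) installs the chelating, dipole-stabilising group needed for alpha-lithiation.

Step 5 (key step)
Reactants: 9 allyl N,N-diisopropylcarbamate; 7 (2E,4Z,7Z)-deca-2,4,7-trienal
Product: 12 (1Z,4R,5E,7Z,10Z)-4-hydroxytrideca-1,5,7,10-tetraen-1-yl N,N-diisopropylcarbamate, via lithiated carbamate 10 (not isolated), via allyltitanate 11 (not isolated)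
Conditions: 9 (1.3 equiv), n-BuLi, (+)-sparteine, toluene, −78 °C, 30 min; Ti(OiPr)4 (3.9 equiv), −78 °C, 20 min; 7, −78 °C, 2 h; H2O quench, filtration
Reagents that add atoms: none
Why: Proposed new method: the closest known reaction is the Hoppe sparteine-mediated asymmetric homoaldol reaction of (E)-crotyl N,N-diisopropylcarbamate, extended here to the parent allyl carbamate and a 2,4-dienal; n-BuLi/(+)-sparteine removes the pro-R proton to give the (R)-1-oxyallyllithium 10 (a homoenolate reagent), Ti(OiPr)4 replaces lithium with inversion, and the (S)-titanate 11 attacks the aldehyde carbon 1,2 through its gamma-carbon in a chair Zimmerman–Traxler transition state with the carbamoyloxy group axial and the trienyl group equatorial, which fixes the carbinol as R and the enol carbamate as Z in one event.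

Step 6
Reactants: 13 1-(2,6-dihydroxy-4-methoxyphenyl)ethan-1-one; 14 1-bromo-3-chloropropane
Product: 16 5-chloro-1-(2,6-dihydroxy-4-methoxyphenyl)pentan-1-one, via trilithio polyanion 15 (not isolated)
Conditions: LiN(iPr)2 (3.3 equiv), THF/DMPU, −78 to 0 °C; 14 (0.9 equiv), 0 °C to rt; 1 M HCl quench
Reagents that add atoms: none
Why: In this polyanion alkylation the last-formed enolate carbon is by far the most nucleophilic site and displaces bromide (SN2) in preference to chloride, so no phenol protection is needed.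

Step 7
Reactants: 16 5-chloro-1-(2,6-dihydroxy-4-methoxyphenyl)pentan-1-one
Product: 17 (1Z)-1-{2,6-bis[(tert-butyldimethylsilyl)oxy]-4-methoxyphenyl}-1-[(tert-butyldimethylsilyl)oxy]-5-chloropent-1-ene
Conditions: TBSOTf (3.6 equiv), Et3N (5 equiv), CH2Cl2, 0 °C to rt
Reagents that add atoms: tert-butyldimethylsilyl trifluoromethanesulfonate, CC(C)(C)[Si](C)(C)OS(=O)(=O)C(F)(F)F
Why: Silyl triflate/amine soft enolisation together with phenol silylation masks all three acidic or electrophilic sites at once, and the Z silyl enol ether is favoured because it keeps the twisted aryl group away from the chain.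

Step 8
Reactants: 17 (1Z)-1-{2,6-bis[(tert-butyldimethylsilyl)oxy]-4-methoxyphenyl}-1-[(tert-butyldimethylsilyl)oxy]-5-chloropent-1-ene; 12 (1Z,4R,5E,7Z,10Z)-4-hydroxytrideca-1,5,7,10-tetraen-1-yl N,N-diisopropylcarbamate
Product: 20 (1Z,6Z,9R,10E,12Z,15Z)-1-{2,6-bis[(tert-butyldimethylsilyl)oxy]-4-methoxyphenyl}-1-[(tert-butyldimethylsilyl)oxy]octadeca-1,6,10,12,15-pentaen-9-ol, via Grignard reagent 18 (not isolated), via chloromagnesium alkoxide 19 (not isolated)
Conditions: 17 (2.5 equiv), Mg, THF, reflux; separately 12, MeMgCl (1.0 equiv), THF, 0 °C; combine, Ni(acac)2 (10 mol %), THF/Et2O, 0 to 23 °C, 12 h; H2O quench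
Reagents that add atoms: none
Why: In this Kumada–Corriu-type C(sp2)–O cross-coupling, zerovalent nickel inserts into the vinyl C–O bond of the enol carbamate, the only activated C–O bond within reach at room temperature, and alkyl transfer and reductive elimination proceed with retention, so the 6Z geometry is kept and C9 is untouched.

Step 9
Reactants: 20 (1Z,6Z,9R,10E,12Z,15Z)-1-{2,6-bis[(tert-butyldimethylsilyl)oxy]-4-methoxyphenyl}-1-[(tert-butyldimethylsilyl)oxy]octadeca-1,6,10,12,15-pentaen-9-ol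
Product: 21 (6Z,9R,10E,12Z,15Z)-1-(2,6-dihydroxy-4-methoxyphenyl)-9-hydroxyoctadeca-6,10,12,15-tetraen-1-one
Conditions: Bu4NF (3.5 equiv), AcOH (3.5 equiv), THF, 0 °C
Reagents that add atoms: none
Why: Acetic-acid-buffered fluoride desilylation frees both phenols and turns the silyl enol ether into the ketone without acid or base strong enough to ionise the dienyl carbinol or isomerise the skipped polyene.

## Compound list
1 | (Z)-hex-3-en-1-ol | CC/C=C\CCO | starting material
2 | (Z)-1-iodohex-3-ene | CC/C=C\CCI | intermediate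
3 | [(Z)-hex-3-en-1-yl]triphenylphosphonium iodide | CC/C=C\CC[P+](c1ccccc1)(c1ccccc1)c1ccccc1.[I-] | intermediate
4 | (E)-4,4-dimethoxybut-2-enal | COC(OC)/C=C/C=O | starting material
5 | [(Z)-hex-3-en-1-ylidene]triphenylphosphorane (in situ) | CC/C=C\CC=P(c1ccccc1)(c1ccccc1)c1ccccc1 | intermediate
6 | (2E,4Z,7Z)-1,1-dimethoxydeca-2,4,7-triene (in situ) | CC/C=C\C/C=C\C=C\C(OC)OC | intermediate
7 | (2E,4Z,7Z)-deca-2,4,7-trienal | CC/C=C\C/C=C\C=C\C=O | intermediate
8 | prop-2-en-1-ol | C=CCO | starting material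
9 | allyl N,N-diisopropylcarbamate | C=CCOC(=O)N(C(C)C)C(C)C | intermediate
10 | (R)-1-lithioallyl N,N-diisopropylcarbamate, (+)-sparteine complex, ligand not drawn (in situ) | [Li][C@@H](OC(=O)N(C(C)C)C(C)C)C=C | intermediate
11 | lithium (S)-[1-(diisopropylcarbamoyloxy)allyl]tetraisopropoxytitanate (in situ) | [Li+].CC(C)O[Ti-](OC(C)C)(OC(C)C)(OC(C)C)[C@H](OC(=O)N(C(C)C)C(C)C)C=C | intermediate
12 | (1Z,4R,5E,7Z,10Z)-4-hydroxytrideca-1,5,7,10-tetraen-1-yl N,N-diisopropylcarbamate | CC/C=C\C/C=C\C=C\[C@H](O)C/C=C\OC(=O)N(C(C)C)C(C)C | intermediate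
13 | 1-(2,6-dihydroxy-4-methoxyphenyl)ethan-1-one | CC(=O)c1c(O)cc(OC)cc1O | starting material
14 | 1-bromo-3-chloropropane | ClCCCBr | starting material
15 | trilithium salt (enolate and bis-phenoxide) of 13 (in situ) | C=C(O[Li])c1c(O[Li])cc(OC)cc1O[Li] | intermediate
16 | 5-chloro-1-(2,6-dihydroxy-4-methoxyphenyl)pentan-1-one | ClCCCCC(=O)c1c(O)cc(OC)cc1O | intermediate
17 | (1Z)-1-{2,6-bis[(tert-butyldimethylsilyl)oxy]-4-methoxyphenyl}-1-[(tert-butyldimethylsilyl)oxy]-5-chloropent-1-ene | ClCCC/C=C(\O[Si](C)(C)C(C)(C)C)c1c(O[Si](C)(C)C(C)(C)C)cc(OC)cc1O[Si](C)(C)C(C)(C)C | intermediate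
18 | [(4Z)-5-{2,6-bis[(tert-butyldimethylsilyl)oxy]-4-methoxyphenyl}-5-[(tert-butyldimethylsilyl)oxy]pent-4-en-1-yl]magnesium chloride (in situ) | Cl[Mg]CCC/C=C(\O[Si](C)(C)C(C)(C)C)c1c(O[Si](C)(C)C(C)(C)C)cc(OC)cc1O[Si](C)(C)C(C)(C)C | intermediate
19 | chloromagnesium alkoxide of 12 (in situ) | CC/C=C\C/C=C\C=C\[C@H](O[Mg]Cl)C/C=C\OC(=O)N(C(C)C)C(C)C | intermediate
20 | (1Z,6Z,9R,10E,12Z,15Z)-1-{2,6-bis[(tert-butyldimethylsilyl)oxy]-4-methoxyphenyl}-1-[(tert-butyldimethylsilyl)oxy]octadeca-1,6,10,12,15-pentaen-9-ol | CC/C=C\C/C=C\C=C\[C@H](O)C/C=C\CCC/C=C(\O[Si](C)(C)C(C)(C)C)c1c(O[Si](C)(C)C(C)(C)C)cc(OC)cc1O[Si](C)(C)C(C)(C)C | intermediate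
21 | (6Z,9R,10E,12Z,15Z)-1-(2,6-dihydroxy-4-methoxyphenyl)-9-hydroxyoctadeca-6,10,12,15-tetraen-1-one | CC/C=C\C/C=C\C=C\[C@H](O)C/C=C\CCCCC(=O)c1c(O)cc(OC)cc1O | target

## Step count and risks
Total step count: 9.
Longest linear sequence: 6 steps (1, 2, 3, 5, 8, 9).

**Step 5.**
- Risk: the unsubstituted 1-oxyallyllithium may racemise before it is titanated. The sense of induction is inferred from the crotyl series; the antipodal ligand is equally available if it turns out opposite.
- Fallback, from 9 and 7 back to 12: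
  - Run the homoaldol addition without a chiral ligand (n-BuLi/TMEDA, then Ti(OiPr)4, then 7). This gives racemic (1Z,5E,7Z,10Z)-4-hydroxytrideca-1,5,7,10-tetraen-1-yl N,N-diisopropylcarbamate F1.
  - Oxidise F1 with MnO2 in CH2Cl2 to (1Z,5E,7Z,10Z)-4-oxotrideca-1,5,7,10-tetraen-1-yl N,N-diisopropylcarbamate F2.
  - Set the stereocentre by Corey–Bakshi–Shibata reduction with the (S)-methyl oxazaborolidine and catecholborane at −78 °C. The trienyl arm acts as the large group, so the 4R alcohol 12 results.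

**Step 8.**
- Risk: nickel may ionise the dienylic alkoxide, bind or isomerise the diene, or reduce the enol carbamate through beta-hydride elimination.
- Fallback, from 12 and 17 back to 20, without any C–O cross-coupling:
  - Treat 12 with LiN(iPr)2 (4 equiv, THF, −78 to 0 °C). Lithium carbamate is lost in an anti E2 elimination, giving (4R,5E,7Z,10Z)-trideca-5,7,10-trien-1-yn-4-ol F3.
  - Convert 17 with NaI in acetone into (1Z)-1-{2,6-bis[(tert-butyldimethylsilyl)oxy]-4-methoxyphenyl}-1-[(tert-butyldimethylsilyl)oxy]-5-iodopent-1-ene F4.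
  - Alkylate the alkoxide–acetylide dianion of F3 (n-BuLi, 2 equiv, THF/DMPU) with F4. This gives (1Z,9R,10E,12Z,15Z)-1-{2,6-bis[(tert-butyldimethylsilyl)oxy]-4-methoxyphenyl}-1-[(tert-butyldimethylsilyl)oxy]octadeca-1,10,12,15-tetraen-6-yn-9-ol F5.
  - Semihydrogenate the isolated alkyne of F5 over Pd/CaCO3 poisoned with Pb(OAc)2 and quinoline to reach 20.

**Step 6.**
- Risk: the trianion may be poorly soluble, and O-alkylation or double alkylation may compete.
- Fallback, from 13 back to 17, using a simple mono-enolate in place of a polyanion: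
  - Silylate 13 first (TBSOTf, 2,6-lutidine) to 1-{2,6-bis[(tert-butyldimethylsilyl)oxy]-4-methoxyphenyl}ethan-1-one F6.
  - Alkylate its lithium enolate (LiN(iPr)2, 1.1 equiv) with 14 to give 1-{2,6-bis[(tert-butyldimethylsilyl)oxy]-4-methoxyphenyl}-5-chloropentan-1-one F7.
  - Convert F7 with TBSOTf/Et3N into 17.

## Further compounds
F1 | step 5 | racemic (1Z,5E,7Z,10Z)-4-hydroxytrideca-1,5,7,10-tetraen-1-yl N,N-diisopropylcarbamate | CC/C=C\C/C=C\C=C\C(O)C/C=C\OC(=O)N(C(C)C)C(C)C
F2 | step 5 | (1Z,5E,7Z,10Z)-4-oxotrideca-1,5,7,10-tetraen-1-yl N,N-diisopropylcarbamate | CC/C=C\C/C=C\C=C\C(=O)C/C=C\OC(=O)N(C(C)C)C(C)C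
F3 | step 8 | (4R,5E,7Z,10Z)-trideca-5,7,10-trien-1-yn-4-ol | CC/C=C\C/C=C\C=C\[C@H](O)CC#C
F4 | step 8 | (1Z)-1-{2,6-bis[(tert-butyldimethylsilyl)oxy]-4-methoxyphenyl}-1-[(tert-butyldimethylsilyl)oxy]-5-iodopent-1-ene | ICCC/C=C(\O[Si](C)(C)C(C)(C)C)c1c(O[Si](C)(C)C(C)(C)C)cc(OC)cc1O[Si](C)(C)C(C)(C)C
F5 | step 8 | (1Z,9R,10E,12Z,15Z)-1-{2,6-bis[(tert-butyldimethylsilyl)oxy]-4-methoxyphenyl}-1-[(tert-butyldimethylsilyl)oxy]octadeca-1,10,12,15-tetraen-6-yn-9-ol | CC/C=C\C/C=C\C=C\[C@H](O)CC#CCCC/C=C(\O[Si](C)(C)C(C)(C)C)c1c(O[Si](C)(C)C(C)(C)C)cc(OC)cc1O[Si](C)(C)C(C)(C)C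
F6 | step 6 | 1-{2,6-bis[(tert-butyldimethylsilyl)oxy]-4-methoxyphenyl}ethan-1-one | CC(=O)c1c(O[Si](C)(C)C(C)(C)C)cc(OC)cc1O[Si](C)(C)C(C)(C)C
F7 | step 6 | 1-{2,6-bis[(tert-butyldimethylsilyl)oxy]-4-methoxyphenyl}-5-chloropentan-1-one | ClCCCCC(=O)c1c(O[Si](C)(C)C(C)(C)C)cc(OC)cc1O[Si](C)(C)C(C)(C)C
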